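A direct plan would set C2 and C3 in an open chain: an (E)-γ-aryloxyallylboronate A1 would add to bis-silylated 5-hydroxyvanillin
under chiral phosphoric acid control to give the anti aryloxy alcohol A2, a copper-catalysed C–O coupling would close the dioxane
ring (cis vinyl compound A3), ozonolysis–reduction would give alcohol A4, and a Suzuki coupling and desilylation would finish.
Weakest would be the allylboration: an O-aryl allylboronate with a di-ortho-substituted aryl group would be untested, and both
the anti ratio and the enantioselectivity would rest on it.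
The copper-catalysed ring closure would ask a hindered secondary benzylic alkoxide to displace iodide beside a bromide at high dilution.
The ozonolysis–reduction would add length only: it would trim a vinyl group to CH2OH through an epimerisable α-aryloxy aldehyde.

The cis pair C2(aryl)/C3(CH2OH) of the dioxane ring is the syn-dihydro form of an enediol diether, so both centres are traced back to the C2=C3 bond of a flat, achiral 1,4-benzodioxine whose C3 substituent is a carboxylic acid. Ring C is closed first, without stereochemistry, by condensing 5-hydroxyvanillin with an α-chloro-β-keto ester; one carboxylate-directed iridium hydrogenation then adds two hydrogens to one face of the tetrasubstituted enol ether, fixing cis by mechanism and the absolute configuration by the catalyst. The allylboration, the aryl C–O coupling and the vinyl trimming have no counterpart: the directing carboxyl becomes the CH2OH, and the propenol arm is carried as an acrylate.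

Key step: step 6

Assumption: the (Sa,S) spiro ligand is taken to deliver hydrogen to the face that gives the (2S,3S) acid 14, by analogy with α-aryloxy acrylic acids; should the sense prove opposite, the (Ra,R) ligand would be used.
Remark on labels: ring A is the 3-methoxy-4,5-dioxygenated phenyl ring, ring B the benzo ring, ring C the dioxane ring. In the names of the acids and esters the carboxyl-bearing carbon is C2 and the aryl-bearing carbon C3, the reverse of the target numbering.

Step 1
Reactants: 1 3,4-dihydroxy-5-methoxybenzoic acid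
Product: 3 3-methoxy-4,5-bis(pivaloyloxy)benzoic acid, via mixed pivalic anhydride 2 (not isolated)
Conditions: PivCl (3.5 equiv), pyridine (5 equiv), DMAP (5 mol %), CH2Cl2, 0 °C to rt; then THF/aq. NaHCO3, rt, 1 h; acidify to pH 3
Reagents that add atoms: pivaloyl chloride, CC(C)(C)C(=O)Cl
Why: DMAP-catalysed O-acylation (nucleophilic acyl substitution) should esterify both phenols, the mixed anhydride formed at the carboxyl group being hydrolysed by aqueous bicarbonate; pivalates are chosen because they resist carbonate, CF3CO2H and the hydrogenation, deactivate ring A, and fall to hydride in the last step.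

Step 2
Reactants: 3 3-methoxy-4,5-bis(pivaloyloxy)benzoic acid
Product: 6 tert-butyl 3-[3-methoxy-4,5-bis(pivaloyloxy)phenyl]-3-oxopropanoate, via acid chloride 4 (not isolated), via acylmalonic half ester 5 (not isolated)
Conditions: (COCl)2 (1.3 equiv), DMF (cat.), CH2Cl2, 0 °C to rt, evaporate; then HO2CCH2CO2tBu (2 equiv), MgCl2 (2.2 equiv), Et3N (4 equiv), MeCN, 0 °C to rt; cold aq. citric acid
Reagents that add atoms: 3-tert-butoxy-3-oxopropanoic acid (mono-tert-butyl malonate), CC(C)(C)OC(=O)CC(=O)O
Why: Acid chloride formation and C-acylation of the magnesium enolate of the malonic half ester, followed by decarboxylation of the acylmalonic acid on acidification, is the standard two-carbon homologation of an aroyl chloride to a β-keto ester, and the tert-butyl ester is chosen so that the acid can later be freed without base.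

Step 3
Reactants: 6 tert-butyl 3-[3-methoxy-4,5-bis(pivaloyloxy)phenyl]-3-oxopropanoate
Product: 7 tert-butyl 2-chloro-3-[3-methoxy-4,5-bis(pivaloyloxy)phenyl]-3-oxopropanoate (racemic)
Conditions: SO2Cl2 (1.02 equiv), CH2Cl2, 0 °C
Reagents that add atoms: sulfuryl chloride, O=S(=O)(Cl)Cl
Why: Electrophilic α-chlorination of the enol of the β-keto ester with one equivalent of sulfuryl chloride should stop at the monochloride, ring A being deactivated by its acyl and acyloxy groups, and the chloride is preferred to the bromide because it is the poorer halogen donor toward the phenoxide of the next step.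

Step 4
Reactants: 7 tert-butyl 2-chloro-3-[3-methoxy-4,5-bis(pivaloyloxy)phenyl]-3-oxopropanoate; 8 3,4-dihydroxy-5-methoxybenzaldehyde (5-hydroxyvanillin)
Product: 11 tert-butyl 6-formyl-8-methoxy-3-[3-methoxy-4,5-bis(pivaloyloxy)phenyl]-1,4-benzodioxine-2-carboxylate, via keto phenol 9 (not isolated), via cyclic hemiketal 10 (not isolated)
Conditions: K2CO3 (1.05 equiv), MeCN, rt, Ar; filter through a silica pad (EtOAc, 1 % AcOH), evaporate; then (CF3CO)2O (1.5 equiv), pyridine (4 equiv), CH2Cl2, 0 °C to rt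
Reagents that add atoms: none
Why: Williamson etherification (SN2 at the doubly activated C–Cl bond) by the 4-phenoxide of 8, the more acidic one because it is para to the formyl group, puts the oxygen para to the future propenol arm on the ester-bearing carbon, after which the neighbouring 3-OH adds to the aryl ketone (6-exo-trig hemiketal, ring C) and trifluoroacetylation–elimination (E1 through the aryl- and oxygen-stabilised oxocarbenium ion, loss of the acidic proton α to the ester) gives the enol ether, so that the regiochemistry of the whole target is fixed here and no stereocentre remains.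

Step 5
Reactants: 11 tert-butyl 6-formyl-8-methoxy-3-[3-methoxy-4,5-bis(pivaloyloxy)phenyl]-1,4-benzodioxine-2-carboxylate
Product: 13 8-methoxy-3-[3-methoxy-4,5-bis(pivaloyloxy)phenyl]-6-[(E)-3-methoxy-3-oxoprop-1-enyl]-1,4-benzodioxine-2-carboxylic acid, via tert-butyl ester acrylate 12 (not isolated)
Conditions: Ph3P=CHCO2Me (1.3 equiv), CH2Cl2, 40 °C; then CF3CO2H (CH2Cl2/CF3CO2H 3:1), 0 °C to rt
Reagents that add atoms: methyl (triphenylphosphoranylidene)acetate, COC(=O)C=P(c1ccccc1)(c1ccccc1)c1ccccc1
Why: Wittig olefination with the ester-stabilised ylide should give the (E)-acrylate as is usual for such ylides, and acidolysis of the tert-butyl ester (E1 loss of 2-methylpropene) then frees the directing carboxylic acid while the methyl ester, the aryl pivalates and the push–pull enol ether, which is protonated only with difficulty, remain.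

Step 6
Reactants: 13 8-methoxy-3-[3-methoxy-4,5-bis(pivaloyloxy)phenyl]-6-[(E)-3-methoxy-3-oxoprop-1-enyl]-1,4-benzodioxine-2-carboxylic acid
Product: 14 (2S,3S)-8-methoxy-3-[3-methoxy-4,5-bis(pivaloyloxy)phenyl]-6-[(E)-3-methoxy-3-oxoprop-1-enyl]-2,3-dihydro-1,4-benzodioxine-2-carboxylic acid (cis)
Conditions: [Ir(cod)((Sa,S)-L)][B(3,5-(CF3)2C6H3)4] (2 mol %; L = 7-[bis(3,5-di-tert-butylphenyl)phosphino]-7'-[(S)-4-benzyl-4,5-dihydrooxazol-2-yl]-1,1'-spirobiindane), H2 (30 atm), Et3N (0.5 equiv), MeOH, 45 °C, 24 h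
Reagents that add atoms: none
Why: Proposed new method: H2 converts the cationic monovalent iridium precatalyst into a trivalent iridium dihydride that binds 13 through its triethylammonium carboxylate, so that the adjacent C2=C3 bond is held cis to a hydride; migratory insertion and C–H reductive elimination then place both hydrogens on one face, which turns the flat, achiral dioxine into the cis acid because a syn addition cannot give trans. The closest known reactions are the carboxy-directed hydrogenations of α-aryloxy and of tetrasubstituted α,β-unsaturated acids and of 1,4-benzodioxine-2-carboxylic acid with iridium complexes of the same spiro phosphine–oxazoline ligands; new here is the fully substituted, ring-embedded β-aryl-β-aryloxy acrylic acid. No ring is closed in this step. Both stereocentres are set by the catalyst, whose spiro pocket selects the alkene face to which hydride is delivered while the carboxylate is bound, and their cis relation follows from the suprafacial mechanism. The step needs chemoselectivity for the tetrasubstituted enol ether over the ring B acrylate and the aryl pivalates: this catalyst type should reduce only alkenes that carry a free carboxyl group beside them, the methyl acrylate has none, and with substoichiometric amine in methanol no free base is present to attack the pivalates or to epimerise the product carboxylate.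

Step 7
Reactants: 14 (2S,3S)-8-methoxy-3-[3-methoxy-4,5-bis(pivaloyloxy)phenyl]-6-[(E)-3-methoxy-3-oxoprop-1-enyl]-2,3-dihydro-1,4-benzodioxine-2-carboxylic acid
Product: 16 5-[(2S,3R)-3-(hydroxymethyl)-7-[(E)-3-hydroxyprop-1-enyl]-5-methoxy-2,3-dihydro-1,4-benzodioxin-2-yl]-3-methoxybenzene-1,2-diol (CNP0174261.1), via cis methyl ester 15 (not isolated)
Conditions: TMSCHN2 (1.3 equiv), PhMe/MeOH 4:1, 0 °C; evaporate; then iBu2AlH (DIBAL-H, 12 equiv), CH2Cl2, −78 to 0 °C, Ar; EtOAc, then aq. KNaC4H4O6/NaH2PO4 (pH 6)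
Reagents that add atoms: none
Why: O-Methylation of the acid by the diazoalkane (no base, hence no enolisation α to the ester) and exhaustive hydride reduction with iBu2AlH should turn the saturated ester into CH2OH and the cinnamate into the (E)-allylic alcohol (1,2-reduction) and cleave both aryl pivalates reductively, all at or below 0 °C and without a free phenoxide, so that neither stereocentre is touched (the descriptor of the CH2OH-bearing carbon changes from S to R only through the change in priorities).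

## Compound list
1 | 3,4-dihydroxy-5-methoxybenzoic acid | COc1cc(C(=O)O)cc(O)c1O | starting material
2 | 3-methoxy-4,5-bis(pivaloyloxy)benzoic pivalic anhydride (not isolated) | COc1cc(C(=O)OC(=O)C(C)(C)C)cc(OC(=O)C(C)(C)C)c1OC(=O)C(C)(C)C | intermediate
3 | 3-methoxy-4,5-bis(pivaloyloxy)benzoic acid | COc1cc(C(=O)O)cc(OC(=O)C(C)(C)C)c1OC(=O)C(C)(C)C | intermediate
4 | 3-methoxy-4,5-bis(pivaloyloxy)benzoyl chloride (not isolated) | COc1cc(C(=O)Cl)cc(OC(=O)C(C)(C)C)c1OC(=O)C(C)(C)C | intermediate
5 | 2-(tert-butoxycarbonyl)-3-[3-methoxy-4,5-bis(pivaloyloxy)phenyl]-3-oxopropanoic acid (not isolated) | COc1cc(C(=O)C(C(=O)O)C(=O)OC(C)(C)C)cc(OC(=O)C(C)(C)C)c1OC(=O)C(C)(C)C | intermediate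
6 | tert-butyl 3-[3-methoxy-4,5-bis(pivaloyloxy)phenyl]-3-oxopropanoate | COc1cc(C(=O)CC(=O)OC(C)(C)C)cc(OC(=O)C(C)(C)C)c1OC(=O)C(C)(C)C | intermediate
7 | tert-butyl 2-chloro-3-[3-methoxy-4,5-bis(pivaloyloxy)phenyl]-3-oxopropanoate (racemic) | COc1cc(C(=O)C(Cl)C(=O)OC(C)(C)C)cc(OC(=O)C(C)(C)C)c1OC(=O)C(C)(C)C | intermediate
8 | 3,4-dihydroxy-5-methoxybenzaldehyde (5-hydroxyvanillin) | COc1cc(C=O)cc(O)c1O | starting material
9 | tert-butyl 2-(4-formyl-2-hydroxy-6-methoxyphenoxy)-3-[3-methoxy-4,5-bis(pivaloyloxy)phenyl]-3-oxopropanoate (racemic, not isolated) | COc1cc(C(=O)C(Oc2c(O)cc(C=O)cc2OC)C(=O)OC(C)(C)C)cc(OC(=O)C(C)(C)C)c1OC(=O)C(C)(C)C | intermediate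
10 | tert-butyl 6-formyl-3-hydroxy-8-methoxy-3-[3-methoxy-4,5-bis(pivaloyloxy)phenyl]-2,3-dihydro-1,4-benzodioxine-2-carboxylate (ring tautomer of 9, mixture of diastereomers, not isolated) | COc1cc(C2(O)Oc3cc(C=O)cc(OC)c3OC2C(=O)OC(C)(C)C)cc(OC(=O)C(C)(C)C)c1OC(=O)C(C)(C)C | intermediate
11 | tert-butyl 6-formyl-8-methoxy-3-[3-methoxy-4,5-bis(pivaloyloxy)phenyl]-1,4-benzodioxine-2-carboxylate | COc1cc(C2=C(C(=O)OC(C)(C)C)Oc3c(OC)cc(C=O)cc3O2)cc(OC(=O)C(C)(C)C)c1OC(=O)C(C)(C)C | intermediate
12 | tert-butyl 8-methoxy-3-[3-methoxy-4,5-bis(pivaloyloxy)phenyl]-6-[(E)-3-methoxy-3-oxoprop-1-enyl]-1,4-benzodioxine-2-carboxylate (not isolated) | COc1cc(C2=C(C(=O)OC(C)(C)C)Oc3c(OC)cc(/C=C/C(=O)OC)cc3O2)cc(OC(=O)C(C)(C)C)c1OC(=O)C(C)(C)C | intermediate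
13 | 8-methoxy-3-[3-methoxy-4,5-bis(pivaloyloxy)phenyl]-6-[(E)-3-methoxy-3-oxoprop-1-enyl]-1,4-benzodioxine-2-carboxylic acid | COc1cc(C2=C(C(=O)O)Oc3c(OC)cc(/C=C/C(=O)OC)cc3O2)cc(OC(=O)C(C)(C)C)c1OC(=O)C(C)(C)C | intermediate
14 | (2S,3S)-8-methoxy-3-[3-methoxy-4,5-bis(pivaloyloxy)phenyl]-6-[(E)-3-methoxy-3-oxoprop-1-enyl]-2,3-dihydro-1,4-benzodioxine-2-carboxylic acid (cis) | COc1cc([C@@H]2Oc3cc(/C=C/C(=O)OC)cc(OC)c3O[C@@H]2C(=O)O)cc(OC(=O)C(C)(C)C)c1OC(=O)C(C)(C)C | intermediate
15 | methyl (2S,3S)-8-methoxy-3-[3-methoxy-4,5-bis(pivaloyloxy)phenyl]-6-[(E)-3-methoxy-3-oxoprop-1-enyl]-2,3-dihydro-1,4-benzodioxine-2-carboxylate (cis, not isolated) | COc1cc([C@@H]2Oc3cc(/C=C/C(=O)OC)cc(OC)c3O[C@@H]2C(=O)OC)cc(OC(=O)C(C)(C)C)c1OC(=O)C(C)(C)C | intermediate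
16 | 5-[(2S,3R)-3-(hydroxymethyl)-7-[(E)-3-hydroxyprop-1-enyl]-5-methoxy-2,3-dihydro-1,4-benzodioxin-2-yl]-3-methoxybenzene-1,2-diol | COc1cc([C@@H]2Oc3cc(/C=C/CO)cc(OC)c3O[C@@H]2CO)cc(O)c1O | target

Total step count: 7. Longest linear sequence: 7 steps (from 1; compound 8 is bought and enters at step 4).

Steps most likely to fail

Step 6 (proposed new method). The catalyst may fail to turn over on the fully substituted push–pull double bond, discriminate its faces poorly, or attack the acrylate. The fallback would set the relative and the absolute configuration separately by known means, setting out from aldehyde 11 and coming back at acid 14. Heterogeneous hydrogenation (H2, 4 atm, Rh/Al2O3, EtOAc), which adds hydrogen suprafacially from the metal surface and also reduces the formyl group, should give racemic cis tert-butyl 6-(hydroxymethyl)-8-methoxy-3-[3-methoxy-4,5-bis(pivaloyloxy)phenyl]-2,3-dihydro-1,4-benzodioxine-2-carboxylate F1. Rhodium is chosen over palladium to spare the benzylic C–O bond. MnO2 in CH2Cl2 would restore the aldehyde, giving the racemic cis 6-formyl ester F2. Preparative chromatography on a chiral stationary phase would provide the (2S,3S) 6-formyl ester F3. The Wittig reaction and CF3CO2H treatment of step 5 would then lead through the cis tert-butyl ester acrylate F4 to 14.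

Step 4. Alkylation may occur at the wrong phenol oxygen, or the hemiketal may fragment or lactonise instead of dehydrating. The fallback would fix the order of the two C–O bond formations by a halogen, setting out from chloride 7 and coming back at benzodioxine 11. Chloride 7 would be combined with 4-hydroxy-3-iodo-5-methoxybenzaldehyde (5-iodovanillin) F5, which has a single phenol (K2CO3, MeCN), to give tert-butyl 2-(4-formyl-2-iodo-6-methoxyphenoxy)-3-[3-methoxy-4,5-bis(pivaloyloxy)phenyl]-3-oxopropanoate F6. A copper-catalysed intramolecular O-arylation of the β-keto ester enolate (CuI, 1,10-phenanthroline, K3PO4, dioxane, 90 °C) would then join the enol oxygen to the iodine-bearing carbon and give 11 without a hemiketal; C-arylation is excluded because it would need a four-membered ring.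

Step 7. The cis configuration may be lost by opening of the benzylic C–O bond once the para oxygen is unmasked as an aluminium phenoxide, or the catechol may be held back as an aluminium chelate. The fallback would release the phenols with fluoride instead of hydride after exchanging the protecting groups at the achiral stage, setting out from acid 13 and coming back at target 16. K2CO3 in MeOH (rt, Ar), harmless while no stereocentre is present, would remove both pivalates to give 3-(3,4-dihydroxy-5-methoxyphenyl)-8-methoxy-6-[(E)-3-methoxy-3-oxoprop-1-enyl]-1,4-benzodioxine-2-carboxylic acid F7. TBSCl and imidazole in DMF, with an aqueous work-up that cleaves the silyl ester, would give the 3-[3-methoxy-4,5-bis(tert-butyldimethylsilyloxy)phenyl] acid F8. Hydrogenation as in step 6 would give the (2S,3S) cis bis-silyl acid F9. TMSCHN2 and then iBu2AlH, which spares aryl silyl ethers, would lead through the cis bis-silyl methyl ester F10 to the bis(tert-butyldimethylsilyl) ether of the target F11. Bu4NF buffered with AcOH (THF, 0 °C) would then give 16.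

Further compounds
F1 | step 6 | tert-butyl (2S,3S)-6-(hydroxymethyl)-8-methoxy-3-[3-methoxy-4,5-bis(pivaloyloxy)phenyl]-2,3-dihydro-1,4-benzodioxine-2-carboxylate, cis, as the racemate | COc1cc([C@@H]2Oc3cc(CO)cc(OC)c3O[C@@H]2C(=O)OC(C)(C)C)cc(OC(=O)C(C)(C)C)c1OC(=O)C(C)(C)C
F2 | step 6 | tert-butyl (2S,3S)-6-formyl-8-methoxy-3-[3-methoxy-4,5-bis(pivaloyloxy)phenyl]-2,3-dihydro-1,4-benzodioxine-2-carboxylate, cis, as the racemate | COc1cc([C@@H]2Oc3cc(C=O)cc(OC)c3O[C@@H]2C(=O)OC(C)(C)C)cc(OC(=O)C(C)(C)C)c1OC(=O)C(C)(C)C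
F3 | step 6 | tert-butyl (2S,3S)-6-formyl-8-methoxy-3-[3-methoxy-4,5-bis(pivaloyloxy)phenyl]-2,3-dihydro-1,4-benzodioxine-2-carboxylate, single enantiomer | COc1cc([C@@H]2Oc3cc(C=O)cc(OC)c3O[C@@H]2C(=O)OC(C)(C)C)cc(OC(=O)C(C)(C)C)c1OC(=O)C(C)(C)C
F4 | step 6 | tert-butyl (2S,3S)-8-methoxy-3-[3-methoxy-4,5-bis(pivaloyloxy)phenyl]-6-[(E)-3-methoxy-3-oxoprop-1-enyl]-2,3-dihydro-1,4-benzodioxine-2-carboxylate | COc1cc([C@@H]2Oc3cc(/C=C/C(=O)OC)cc(OC)c3O[C@@H]2C(=O)OC(C)(C)C)cc(OC(=O)C(C)(C)C)c1OC(=O)C(C)(C)C
F5 | step 4 | 4-hydroxy-3-iodo-5-methoxybenzaldehyde (5-iodovanillin, purchased) | COc1cc(C=O)cc(I)c1O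
F6 | step 4 | tert-butyl 2-(4-formyl-2-iodo-6-methoxyphenoxy)-3-[3-methoxy-4,5-bis(pivaloyloxy)phenyl]-3-oxopropanoate (racemic) | COc1cc(C(=O)C(Oc2c(I)cc(C=O)cc2OC)C(=O)OC(C)(C)C)cc(OC(=O)C(C)(C)C)c1OC(=O)C(C)(C)C
F7 | step 7 | 3-(3,4-dihydroxy-5-methoxyphenyl)-8-methoxy-6-[(E)-3-methoxy-3-oxoprop-1-enyl]-1,4-benzodioxine-2-carboxylic acid | COc1cc(C2=C(C(=O)O)Oc3c(OC)cc(/C=C/C(=O)OC)cc3O2)cc(O)c1O
F8 | step 7 | 3-[3-methoxy-4,5-bis(tert-butyldimethylsilyloxy)phenyl]-8-methoxy-6-[(E)-3-methoxy-3-oxoprop-1-enyl]-1,4-benzodioxine-2-carboxylic acid | COc1cc(C2=C(C(=O)O)Oc3c(OC)cc(/C=C/C(=O)OC)cc3O2)cc(O[Si](C)(C)C(C)(C)C)c1O[Si](C)(C)C(C)(C)C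
F9 | step 7 | (2S,3S)-3-[3-methoxy-4,5-bis(tert-butyldimethylsilyloxy)phenyl]-8-methoxy-6-[(E)-3-methoxy-3-oxoprop-1-enyl]-2,3-dihydro-1,4-benzodioxine-2-carboxylic acid (cis) | COc1cc([C@@H]2Oc3cc(/C=C/C(=O)OC)cc(OC)c3O[C@@H]2C(=O)O)cc(O[Si](C)(C)C(C)(C)C)c1O[Si](C)(C)C(C)(C)C
F10 | step 7 | methyl (2S,3S)-3-[3-methoxy-4,5-bis(tert-butyldimethylsilyloxy)phenyl]-8-methoxy-6-[(E)-3-methoxy-3-oxoprop-1-enyl]-2,3-dihydro-1,4-benzodioxine-2-carboxylate (cis) | COc1cc([C@@H]2Oc3cc(/C=C/C(=O)OC)cc(OC)c3O[C@@H]2C(=O)OC)cc(O[Si](C)(C)C(C)(C)C)c1O[Si](C)(C)C(C)(C)C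
F11 | step 7 | [(2R,3S)-3-[3-methoxy-4,5-bis(tert-butyldimethylsilyloxy)phenyl]-6-[(E)-3-hydroxyprop-1-enyl]-8-methoxy-2,3-dihydro-1,4-benzodioxin-2-yl]methanol (cis, bis-silyl ether of the target) | COc1cc([C@@H]2Oc3cc(/C=C/CO)cc(OC)c3O[C@@H]2CO)cc(O[Si](C)(C)C(C)(C)C)c1O[Si](C)(C)C(C)(C)C
A1 | direct plan | 2-[(E)-3-(4-bromo-2-iodo-6-methoxyphenoxy)prop-2-enyl]-4,4,5,5-tetramethyl-1,3,2-dioxaborolane | COc1cc(Br)cc(I)c1O/C=C/CB1OC(C)(C)C(C)(C)O1
A2 | direct plan | (1S,2R)-2-(4-bromo-2-iodo-6-methoxyphenoxy)-1-[3-methoxy-4,5-bis(triisopropylsilyloxy)phenyl]but-3-en-1-ol | COc1cc([C@H](O)[C@@H](C=C)Oc2c(I)cc(Br)cc2OC)cc(O[Si](C(C)C)(C(C)C)C(C)C)c1O[Si](C(C)C)(C(C)C)C(C)C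
A3 | direct plan | (2S,3R)-7-bromo-3-ethenyl-5-methoxy-2-[3-methoxy-4,5-bis(triisopropylsilyloxy)phenyl]-2,3-dihydro-1,4-benzodioxine (cis) | COc1cc([C@@H]2Oc3cc(Br)cc(OC)c3O[C@@H]2C=C)cc(O[Si](C(C)C)(C(C)C)C(C)C)c1O[Si](C(C)C)(C(C)C)C(C)C
A4 | direct plan | cis-(2S,3R)-7-bromo-3-(hydroxymethyl)-5-methoxy-2-[3-methoxy-4,5-bis(triisopropylsilyloxy)phenyl]-2,3-dihydro-1,4-benzodioxine | COc1cc([C@@H]2Oc3cc(Br)cc(OC)c3O[C@@H]2CO)cc(O[Si](C(C)C)(C(C)C)C(C)C)c1O[Si](C(C)C)(C(C)C)C(C)C
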